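Both bicyclic halves are drawn from one trans-fused oxepanone–cyclohexane block and joined late by olefination and hydrogenation. Everything rests on reading the oxepane atoms O1–C2(CH3)2–C3(=O)–C4H2 as a 2,2-dimethylfuran-3(2H)-one whose C5 is the oxygen-bearing ring-fusion carbon. Irradiation of such a furanone, linked through four atoms to an isopropenyl group, forges in one operation the fusion bond to the methyl-bearing quaternary carbon and the CH2–CH2 bond of the oxepane, closing the cyclohexane and a cyclobutane and setting three stereocentres; reductive opening of the cyclobutane then releases the seven-membered ring. The precursor is this furanone carrying a trans-4,5-disubstituted 1,3-dioxane (ethylene link at C4, isopropenyl at C5).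

Key step: step 8

Remark (target): the two tertiary acetates are epimeric, as the SMILES requires. In the alcohol half the acetoxy group is axial, cis to the angular methyl and to the linker; in the ketone half it is equatorial, trans to the linker.

Remark (precursor design): the carbon next to the alkene-bearing stereocentre is carried as a protected alcohol inside a trans-fused acetonide and not as a ketal, so that this stereocentre is never alpha to a carbonyl before the ring is built; the ketone is unmasked in step 14.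

Remark (labels): the bicyclic core is numbered as a 1-benzoxepine: O1, C2 (gem-dimethyl), C3, C4, C5, C5a (C–CH3), C6 (carries the one-carbon arm), C7, C8, C9, C9a (O–CH). From compound 14 on the ring fusion is trans (9a-H anti to 5a-CH3) and the C6 arm is equatorial, cis to 5a-CH3.

Step 1
Reactants: 1 pent-4-yn-1-ol
Product: 3 ethyl (E)-hept-2-en-6-ynoate, via pent-4-ynal 2 (not isolated)
Conditions: PhI(OAc)2, TEMPO (2,2,6,6-tetramethylpiperidin-1-oxyl, 10 mol%), CH2Cl2, 20 °C; then Ph3P=CHCO2Et, 20 °C
Reagents that add atoms: ethyl 2-(triphenyl-λ5-phosphanylidene)acetate, CCOC(=O)C=P(c1ccccc1)(c1ccccc1)c1ccccc1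
Why: The nitroxyl-catalysed oxidation stops at the aldehyde and the stabilised ylide is added to the same flask (one-pot oxidation–Wittig olefination), which should give the E-enoate without isolating the volatile aldehyde.

Step 2
Reactants: 3 ethyl (E)-hept-2-en-6-ynoate
Product: 4 (E)-hept-2-en-6-yn-1-ol
Conditions: iBu2AlH (2.2 equiv), CH2Cl2, −78 °C; Rochelle salt work-up
Reagents that add atoms: none
Why: 1,2-Reduction of the conjugated ester by the aluminium hydride at low temperature should give the allylic alcohol, the alkyne being inert.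

Step 3
Reactants: 4 (E)-hept-2-en-6-yn-1-ol
Product: 5 [(2S,3S)-3-(but-3-yn-1-yl)oxiran-2-yl]methanol
Conditions: Ti(OiPr)4 (10 mol%), L-(+)-diethyl tartrate (12 mol%), t-BuOOH, 4 Å molecular sieves, CH2Cl2, −20 °C
Reagents that add atoms: tert-butyl hydroperoxide, CC(C)(C)OO
Why: Sharpless asymmetric epoxidation; with L-(+)-diethyl tartrate the E-allylic alcohol is epoxidised on the face that gives the (2S,3S)-epoxy alcohol, which fixes the carbons that become C7 and C6 of the core.

Step 4
Reactants: 5 [(2S,3S)-3-(but-3-yn-1-yl)oxiran-2-yl]methanol; 6 isopropenylmagnesium bromide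
Product: 7 (2R,3S)-2-(prop-1-en-2-yl)hept-6-yne-1,3-diol
Conditions: 6 (4 equiv), CuI (10 mol%), THF, −30 → −10 °C; aq. NH4Cl; NaIO4 wash
Reagents that add atoms: none
Why: Copper-catalysed opening of the 2,3-epoxy alcohol by the alkenyl Grignard reagent occurs at C2 with inversion (SN2) and should give the anti 2-alkenyl-1,3-diol; excess reagent covers the O–H and alkyne C–H, and the minor 1,2-diol from C3 attack is destroyed by periodate.

Step 5
Reactants: 7 (2R,3S)-2-(prop-1-en-2-yl)hept-6-yne-1,3-diol
Product: 8 (4S,5R)-4-(but-3-yn-1-yl)-2,2-dimethyl-5-(prop-1-en-2-yl)-1,3-dioxane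
Conditions: 2,2-dimethoxypropane, pyridinium p-toluenesulfonate (5 mol%), CH2Cl2, 20 °C
Reagents that add atoms: 2,2-dimethoxypropane, COC(C)(C)OC
Why: Acid-catalysed transketalisation closes the six-membered isopropylidene acetal of the 1,3-diol with both carbon substituents equatorial (trans); this ring is the conformational lock for step 8.

Step 6
Reactants: 8 (4S,5R)-4-(but-3-yn-1-yl)-2,2-dimethyl-5-(prop-1-en-2-yl)-1,3-dioxane; 9 2-acetoxy-2-methylpropanoyl chloride
Product: 10 7-[(4S,5R)-2,2-dimethyl-5-(prop-1-en-2-yl)-1,3-dioxan-4-yl]-2-methyl-3-oxohept-4-yn-2-yl acetate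
Conditions: PdCl2(PPh3)2 (2 mol%), CuI (4 mol%), Et3N, THF, 20 °C
Reagents that add atoms: none
Why: Acyl Sonogashira coupling of the terminal alkyne with the acid chloride should give the ynone under conditions that leave the acetonide untouched; the acid chloride has no alpha hydrogen and cannot form a ketene.

Step 7
Reactants: 10 ynone acetate
Product: 11 5-{2-[(4S,5R)-2,2-dimethyl-5-(prop-1-en-2-yl)-1,3-dioxan-4-yl]ethyl}-2,2-dimethylfuran-3(2H)-one
Conditions: K2CO3 (0.3 equiv), MeOH, 0 → 20 °C
Reagents that add atoms: none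
Why: Methanolysis of the tertiary acetate frees the alkoxide, which adds to the ynone in a 5-endo-dig oxa-Michael cyclisation, the standard closure of alpha′-hydroxy ynones to 3(2H)-furanones.

Step 8
Reactants: 11 furanone–dioxane precursor
Product: 12 tetracyclic photoadduct (2,2-dimethyldihydrofuran-3-one ring cis-fused to a cyclobutane, which is cis-fused to the cyclohexane; the cyclohexane carries the trans-fused 2,2-dimethyl-1,3-dioxane; ring oxygen and C-methyl cis, CH2O arm cis to that methyl)
Conditions: hν (350 nm, Pyrex), degassed MeCN (5 mM), 20 °C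
Reagents that add atoms: none
Why: Excitation of the furanone and intersystem crossing give the triplet enone, which bonds to the tethered alkene to a triplet 1,4-biradical that closes to the cyclobutane after spin inversion. The closest known reaction type is the intramolecular enone–alkene [2+2] photocycloaddition of 3(2H)-furanones and dioxenones, the first half of a de Mayo-type sequence. The cyclohexane closes 6-exo through a chair-like arrangement (furanone C5 to the internal alkene carbon, four-atom tether), and the cyclobutane closes by collapse of the biradical (furanone C4 to the alkene CH2), which can only be cis-fused to both neighbouring rings. Hence the two new quaternary centres carry ring oxygen and methyl cis and the new C4–H centre follows from the cis fusion; their sense relative to the existing centres is set by the trans-fused dioxane, which holds both tether substituents equatorial, and by the furanone stacking with its O–CMe2 edge equatorial and its slim C4–H edge axial, which places the methyl axial and cis to the CH2O arm. The step needs straight rather than crossed closure, secured by the four-atom tether (the crossed adduct would be a strained bridged bicyclo[4.1.1] system), and attack on one alkene face, secured by the stereocentre next to the alkene, whose C–H eclipses the alkene CH2 while the CH2O arm lies anti to the forming bond; light above 340 nm excites only the furanone.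

Step 9
Reactants: 12 tetracyclic photoadduct
Product: 14 tricyclic oxepanone acetonide (trans-fused 2,2,5a-trimethyl-1-benzoxepan-3-one core; 6-CH2O and 7-O tied as trans-fused isopropylidene acetal), via samarium enolate 13 (not isolated)
Conditions: SmI2 (2.1 equiv), HMPA, t-BuOH (2 equiv), THF, −78 °C; aq. NH4Cl
Reagents that add atoms: none
Why: Single-electron reduction gives the ketyl, whose beta-scission (ketyl-induced cyclobutane fragmentation of an enone photoadduct) should break the strained ring-fusion bond that leads to the tertiary alpha-alkoxy radical; a second electron and a proton put hydrogen on C9a from the axial side that the cyclobutane carbon left, so the oxepane stays diequatorial (trans-fused), and the ketone stays masked as the trivalent samarium enolate 13 until the quench, which shields the alpha-alkoxy ketone from further reduction.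

Step 10
Reactants: 14 tricyclic oxepanone acetonide
Product: 15 (3S)-alcohol of 14 (3-OH anti to 5a-CH3)
Conditions: (R)-Me-CBS [(3aR)-1-methyl-3,3-diphenyltetrahydro-1H,3H-pyrrolo[1,2-c][1,3,2]oxazaborole, 0.5 equiv], BH3·SMe2, THF, −20 °C; MeOH
Reagents that add atoms: none
Why: Corey–Bakshi–Shibata reduction; the (R)-oxazaborolidine binds the ketone anti to the bulky O–CMe2 side (large group) and delivers hydride to the face that gives the (3S)-alcohol, the CH2 side being the small group (reagent control).

Step 11
Reactants: 15 (3S)-alcohol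
Product: 16 (3S)-3-benzyloxy acetonide
Conditions: NaH, BnBr, Bu4NI (10 mol%), THF–DMF, 0 → 20 °C
Reagents that add atoms: benzyl bromide, BrCc1ccccc1
Why: Williamson etherification of the hindered secondary alkoxide under iodide catalysis; the benzyl ether should survive every later step until the hydrogenations in steps 23 and 28.

Step 12
Reactants: 16 (3S)-3-benzyloxy acetonide
Product: 17 (3S)-3-benzyloxy-6-(hydroxymethyl)-2,2,5a-trimethyldecahydro-1-benzoxepin-7-ol (7-OH equatorial, trans to the C6 arm)
Conditions: AcOH–H2O (4:1), 40 °C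
Reagents that add atoms: none
Why: Mild aqueous acid hydrolyses the isopropylidene acetal and leaves the benzyl ether and the oxepane intact.

Step 13
Reactants: 17 diol
Product: 18 (3S)-3-benzyloxy-2,2,5a-trimethyl-6-[(triethylsilyloxy)methyl]decahydro-1-benzoxepin-7-ol
Conditions: Et3SiCl (1.05 equiv), imidazole, CH2Cl2, −78 → −30 °C
Reagents that add atoms: chlorotriethylsilane, CC[Si](Cl)(CC)CC
Why: The primary hydroxyl is silylated much faster than the ring secondary one at low temperature (steric selectivity).

Step 14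
Reactants: 18 primary silyl ether
Product: 19 (3S)-3-benzyloxy-2,2,5a-trimethyl-6-[(triethylsilyloxy)methyl]octahydro-1-benzoxepin-7(2H)-one
Conditions: Dess–Martin periodinane, NaHCO3, CH2Cl2, 0 → 20 °C
Reagents that add atoms: none
Why: Buffered Dess–Martin oxidation converts the secondary alcohol into the ketone without base, so the beta-silyloxy ketone should neither eliminate nor epimerise (the C6 arm is already equatorial).

Step 15
Reactants: 19 ketone
Product: 21 (3S)-3-benzyloxy-6-(hydroxymethyl)-2,2,5a,7-tetramethyldecahydro-1-benzoxepin-7-ol (7-OH axial, cis to 5a-CH3 and to the C6 arm), via triethylsilyl ether 20 (not isolated)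
Conditions: MeLi, CeCl3, THF, −78 °C; then 1 M HCl, MeOH, 0 °C
Reagents that add atoms: methyllithium, [Li]C
Why: The organocerium reagent (low basicity, so no enolisation or beta-elimination) adds to the ketone from the equatorial side because the axial 5a-methyl blocks axial attack, giving the axial tertiary alcohol; the acidic work-up removes the primary triethylsilyl group.

Step 16
Reactants: 21 diol (alcohol half)
Product: 22 1-phenyl-1H-tetrazol-5-yl sulfide of 21 (sulfur on the C6 CH2)
Conditions: 1-phenyl-1H-tetrazole-5-thiol, PPh3, diisopropyl azodicarboxylate, THF, 0 → 20 °C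
Reagents that add atoms: 1-phenyl-1H-tetrazole-5-thiol, Sc1nnnn1-c1ccccc1
Why: Mitsunobu thioetherification with the acidic thiol takes place only at the primary alcohol; the tertiary alcohol cannot be activated.

Step 17
Reactants: 22 sulfide
Product: 23 1-phenyl-1H-tetrazol-5-yl sulfone
Conditions: (NH4)6Mo7O24·4H2O (20 mol%), 30% H2O2, EtOH, 0 → 20 °C
Reagents that add atoms: hydrogen peroxide, OO
Why: Molybdate-catalysed peroxide oxidation takes the sulfide to the sulfone and leaves the tertiary alcohol and the benzyl ether untouched.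

Step 18
Reactants: 23 hydroxy sulfone
Product: 24 7-O-trimethylsilyl sulfone (alcohol-half coupling partner)
Conditions: Me3SiOTf, 2,6-lutidine, CH2Cl2, −78 → 0 °C
Reagents that add atoms: trimethylsilyl trifluoromethanesulfonate, C[Si](C)(C)OS(=O)(=O)C(F)(F)F
Why: Silylation of the hindered tertiary alcohol with the silyl triflate removes the alkoxide that could otherwise attack the tetrazole ring during the olefination.

Step 19
Reactants: 19 ketone
Product: 25 (3S)-3-benzyloxy-2,2,5a-trimethyl-7-methylidene-6-[(triethylsilyloxy)methyl]decahydro-1-benzoxepine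
Conditions: Ph3PCH3Br, KOtBu, toluene, 0 → 60 °C
Reagents that add atoms: methyltriphenylphosphonium bromide, C[P+](c1ccccc1)(c1ccccc1)c1ccccc1.[Br-]
Why: Wittig methylenation of the ketone, as practised on the analogous 8-oxo-drimane ketones; the preformed ylide is added cold to limit enolisation of the beta-silyloxy ketone.

Step 20
Reactants: 25 exocyclic alkene
Product: 26 spiro-epoxide at C7 (epoxide oxygen equatorial, CH2 axial)
Conditions: mCPBA, NaHCO3, CH2Cl2, 0 °C
Reagents that add atoms: 3-chloroperoxybenzoic acid, OOC(=O)c1cccc(Cl)c1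
Why: Prilezhaev epoxidation of the exocyclic alkene from the equatorial face, because the axial 5a-methyl shields the other face, should place the epoxide oxygen equatorial.

Step 21
Reactants: 26 spiro-epoxide
Product: 27 (3S)-3-benzyloxy-2,2,5a,7-tetramethyl-6-[(triethylsilyloxy)methyl]decahydro-1-benzoxepin-7-ol (7-OH equatorial, trans to the C6 arm; 7-CH3 axial)
Conditions: LiAlH4, THF, 0 → 50 °C
Reagents that add atoms: none
Why: Hydride opens the epoxide at the primary carbon (SN2), turning the axial CH2 into the axial methyl and leaving the equatorial tertiary alcohol.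

Step 22
Reactants: 27 tertiary alcohol
Product: 28 7-O-triethylsilyl ether of 27
Conditions: Et3SiOTf, 2,6-lutidine, CH2Cl2, −78 → 0 °C
Reagents that add atoms: triethylsilyl trifluoromethanesulfonate, CC[Si](CC)(CC)OS(=O)(=O)C(F)(F)F
Why: The silyl triflate silylates the tertiary alcohol, so that the beta-oxygenated aldehyde made in step 24 cannot undergo retro-aldol cleavage under base.

Step 23
Reactants: 28 bis(silyl ether)
Product: 29 (3S)-alcohol (3-OH free; 6-CH2OSiEt3 and 7-OSiEt3 kept)
Conditions: H2 (1 atm), Pd/C (10%), EtOAc, 20 °C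
Reagents that add atoms: none
Why: Hydrogenolysis of the benzyl ether over palladium frees the C3 alcohol; the silyl ethers are stable in ethyl acetate.

Step 24
Reactants: 29 alcohol
Product: 30 keto aldehyde (3-oxo, 6-formyl, 7-OSiEt3; ketone-half coupling partner)
Conditions: (COCl)2, DMSO, CH2Cl2, −78 → −40 °C; Et3N, −78 → 0 °C
Reagents that add atoms: none
Why: Swern oxidation converts the secondary alcohol into the ketone and, on warming to −40 °C, also cleaves the primary triethylsilyl ether oxidatively to the aldehyde (known selective oxidation of primary triethylsilyl ethers), while the tertiary silyl ether stays.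

Step 25
Reactants: 24 sulfone (alcohol half); 30 keto aldehyde (ketone half)
Product: 31 coupled (E)-alkene (C6–CH=CH–C6′ between the two cores)
Conditions: KN(SiMe3)2 (1.1 equiv), THF, −78 °C; then 30, −78 → 20 °C; aq. NH4Cl
Reagents that add atoms: none
Why: Julia–Kocienski olefination; the metalated tetrazolyl sulfone adds to the aldehyde (far more electrophilic than the hindered ketone), and Smiles rearrangement with loss of SO2 gives the alkene, whose geometry is irrelevant because it is hydrogenated in step 28.

Step 26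
Reactants: 31 coupled alkene
Product: 32 bis(tertiary alcohol)
Conditions: HF·pyridine, pyridine, THF, 0 → 20 °C
Reagents that add atoms: none
Why: Fluoride-mediated desilylation cleaves both tertiary silyl ethers; ketone, alkene and benzyl ether are inert.

Step 27
Reactants: 32 diol
Product: 33 diacetate
Conditions: Ac2O, Sc(OTf)3 (5 mol%), MeCN, −20 °C
Reagents that add atoms: acetic anhydride, CC(=O)OC(C)=O
Why: Lewis-acid-catalysed acylation with acetic anhydride acetylates hindered tertiary alcohols at low temperature without elimination, and the only other hydroxyl is still benzylated.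

Step 28
Reactants: 33 diacetate
Product: 34 CNP0298533.1
Conditions: H2 (1–3 atm), Pd(OH)2/C, EtOAc–EtOH, 20 °C
Reagents that add atoms: none
Why: Heterogeneous hydrogenation saturates the disubstituted alkene and hydrogenolyses the benzyl ether in one operation; ketone and tertiary acetates are untouched and no stereocentre is affected.

Compound list
1 | pent-4-yn-1-ol | OCCCC#C | starting material
2 | pent-4-ynal | O=CCCC#C | intermediate (not isolated)
3 | ethyl (E)-hept-2-en-6-ynoate | CCOC(=O)/C=C/CCC#C | intermediate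
4 | (E)-hept-2-en-6-yn-1-ol | OC/C=C/CCC#C | intermediate
5 | [(2S,3S)-3-(but-3-yn-1-yl)oxiran-2-yl]methanol | OC[C@@H]1O[C@H]1CCC#C | intermediate
6 | isopropenylmagnesium bromide (prop-1-en-2-ylmagnesium bromide) | CC(=C)[Mg]Br | starting material
7 | (2R,3S)-2-(prop-1-en-2-yl)hept-6-yne-1,3-diol | OC[C@H]([C@@H](O)CCC#C)C(C)=C | intermediate
8 | (4S,5R)-4-(but-3-yn-1-yl)-2,2-dimethyl-5-(prop-1-en-2-yl)-1,3-dioxane | C#CCC[C@@H]1OC(C)(C)OC[C@H]1C(C)=C | intermediate
9 | 2-acetoxy-2-methylpropanoyl chloride | CC(=O)OC(C)(C)C(Cl)=O | starting material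
10 | 7-[(4S,5R)-2,2-dimethyl-5-(prop-1-en-2-yl)-1,3-dioxan-4-yl]-2-methyl-3-oxohept-4-yn-2-yl acetate | CC(=O)OC(C)(C)C(=O)C#CCC[C@@H]1OC(C)(C)OC[C@H]1C(C)=C | intermediate
11 | 5-{2-[(4S,5R)-2,2-dimethyl-5-(prop-1-en-2-yl)-1,3-dioxan-4-yl]ethyl}-2,2-dimethylfuran-3(2H)-one (key-step precursor) | CC1(C)OC(=CC1=O)CC[C@@H]2OC(C)(C)OC[C@H]2C(C)=C | intermediate
12 | tetracyclic photoadduct (furanone ring, cyclobutane, cyclohexane, trans-fused dioxane; O and C-methyl cis, CH2O arm cis to the methyl) | O=C1[C@@H]2C[C@@]3(C)[C@@H]4COC(C)(C)O[C@H]4CC[C@@]23OC1(C)C | intermediate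
13 | trivalent samarium enolate of 14 | I[Sm](I)OC1=CC[C@@]2(C)[C@@H]3COC(C)(C)O[C@H]3CC[C@@H]2OC1(C)C | intermediate (not isolated)
14 | tricyclic oxepanone acetonide (trans-fused 1-benzoxepan-3-one; 6-CH2O/7-O isopropylidene acetal) | O=C1CC[C@@]2(C)[C@@H]3COC(C)(C)O[C@H]3CC[C@@H]2OC1(C)C | intermediate
15 | (3S)-alcohol of 14 | O[C@H]1CC[C@@]2(C)[C@@H]3COC(C)(C)O[C@H]3CC[C@@H]2OC1(C)C | intermediate
16 | (3S)-3-benzyloxy acetonide | c1ccccc1CO[C@H]1CC[C@@]2(C)[C@@H]3COC(C)(C)O[C@H]3CC[C@@H]2OC1(C)C | intermediate
17 | (3S)-3-benzyloxy-6-(hydroxymethyl)-2,2,5a-trimethyldecahydro-1-benzoxepin-7-ol | c1ccccc1CO[C@H]1CC[C@@]2(C)[C@H](CO)[C@@H](O)CC[C@@H]2OC1(C)C | intermediate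
18 | primary triethylsilyl ether of 17 | c1ccccc1CO[C@H]1CC[C@@]2(C)[C@H](CO[Si](CC)(CC)CC)[C@@H](O)CC[C@@H]2OC1(C)C | intermediate
19 | (3S)-3-benzyloxy-2,2,5a-trimethyl-6-[(triethylsilyloxy)methyl]octahydro-1-benzoxepin-7(2H)-one | c1ccccc1CO[C@H]1CC[C@@]2(C)[C@H](CO[Si](CC)(CC)CC)C(=O)CC[C@@H]2OC1(C)C | intermediate
20 | axial tertiary alcohol, primary triethylsilyl ether | c1ccccc1CO[C@H]1CC[C@@]2(C)[C@H](CO[Si](CC)(CC)CC)[C@](C)(O)CC[C@@H]2OC1(C)C | intermediate (not isolated)
21 | (3S)-3-benzyloxy-6-(hydroxymethyl)-2,2,5a,7-tetramethyldecahydro-1-benzoxepin-7-ol (7-OH axial) | c1ccccc1CO[C@H]1CC[C@@]2(C)[C@H](CO)[C@](C)(O)CC[C@@H]2OC1(C)C | intermediate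
22 | 1-phenyl-1H-tetrazol-5-yl sulfide of 21 | c1ccccc1CO[C@H]1CC[C@@]2(C)[C@H](CSc3nnnn3-c3ccccc3)[C@](C)(O)CC[C@@H]2OC1(C)C | intermediate
23 | 1-phenyl-1H-tetrazol-5-yl sulfone | c1ccccc1CO[C@H]1CC[C@@]2(C)[C@H](CS(=O)(=O)c3nnnn3-c3ccccc3)[C@](C)(O)CC[C@@H]2OC1(C)C | intermediate
24 | 7-O-trimethylsilyl sulfone | c1ccccc1CO[C@H]1CC[C@@]2(C)[C@H](CS(=O)(=O)c3nnnn3-c3ccccc3)[C@](C)(O[Si](C)(C)C)CC[C@@H]2OC1(C)C | intermediate
25 | 7-methylidene compound | c1ccccc1CO[C@H]1CC[C@@]2(C)[C@H](CO[Si](CC)(CC)CC)C(=C)CC[C@@H]2OC1(C)C | intermediate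
26 | C7 spiro-epoxide (oxygen equatorial) | c1ccccc1CO[C@H]1CC[C@@]2(C)[C@H](CO[Si](CC)(CC)CC)[C@]3(CO3)CC[C@@H]2OC1(C)C | intermediate
27 | equatorial tertiary alcohol (7-CH3 axial) | c1ccccc1CO[C@H]1CC[C@@]2(C)[C@H](CO[Si](CC)(CC)CC)[C@@](C)(O)CC[C@@H]2OC1(C)C | intermediate
28 | 7-O-triethylsilyl ether of 27 | c1ccccc1CO[C@H]1CC[C@@]2(C)[C@H](CO[Si](CC)(CC)CC)[C@@](C)(O[Si](CC)(CC)CC)CC[C@@H]2OC1(C)C | intermediate
29 | debenzylated (3S)-alcohol | O[C@H]1CC[C@@]2(C)[C@H](CO[Si](CC)(CC)CC)[C@@](C)(O[Si](CC)(CC)CC)CC[C@@H]2OC1(C)C | intermediate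
30 | keto aldehyde (3-oxo, 6-formyl, 7-OSiEt3) | O=C1CC[C@@]2(C)[C@H](C=O)[C@@](C)(O[Si](CC)(CC)CC)CC[C@@H]2OC1(C)C | intermediate
31 | coupled (E)-alkene | c1ccccc1CO[C@H]1CC[C@@]2(C)[C@H](/C=C/[C@H]3[C@]4(C)CCC(=O)C(C)(C)O[C@H]4CC[C@]3(C)O[Si](CC)(CC)CC)[C@](C)(O[Si](C)(C)C)CC[C@@H]2OC1(C)C | intermediate
32 | bis(tertiary alcohol) | c1ccccc1CO[C@H]1CC[C@@]2(C)[C@H](/C=C/[C@H]3[C@]4(C)CCC(=O)C(C)(C)O[C@H]4CC[C@]3(C)O)[C@](C)(O)CC[C@@H]2OC1(C)C | intermediate
33 | diacetate | c1ccccc1CO[C@H]1CC[C@@]2(C)[C@H](/C=C/[C@H]3[C@]4(C)CCC(=O)C(C)(C)O[C@H]4CC[C@]3(C)OC(C)=O)[C@](C)(OC(C)=O)CC[C@@H]2OC1(C)C | intermediate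
34 | CNP0298533.1 | CC(=O)O[C@]1(C)CC[C@@H]2OC(C)(C)[C@@H](O)CC[C@@]2(C)[C@@H]1CC[C@H]1[C@]2(C)CCC(=O)C(C)(C)O[C@H]2CC[C@]1(C)OC(C)=O | target

Total step count: 28.
Longest linear sequence: 24 steps (steps 1–14, 19–24, 25–28).

Steps most likely to fail

Step 8. The excited furanone may add to the wrong face of the isopropenyl group, or close in the crossed sense, if the rigid dioxane holds the alkene in an unfavourable rotamer. The fallback moves stereocontrol from the bicyclic template to an open-chain tether. Setting out from diol 7, both hydroxyls are silylated (t-BuMe2SiOTf, 2,6-lutidine) to the bis(tert-butyldimethylsilyl) ether F1. Acylation with 9 under the conditions of step 6 gives the ynone acetate F2, and K2CO3 in MeOH gives the furanone F3. In this flexible tether only the stereocentre next to the alkene steers the closure: its C–H eclipses the alkene, the silyloxymethyl arm lies anti to the forming bond, and both silyloxy groups stay equatorial. Irradiation as in step 8 gives the photoadduct F4, SmI2 the oxepanone F5, the reduction of step 10 the (3S)-alcohol F6, and benzylation the benzyl ether F7. Bu4NF removes both silyl groups and the route is rejoined at diol 17.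

Step 9. The ketyl may break the outer cyclobutane bond (better orbital overlap) or the C–O bond next to the carbonyl instead of the ring-fusion bond, and excess reagent may reduce the alpha-alkoxy ketone further. The fallback is an ionic instead of a radical opening, setting out from 12 and returning at 14. Photoadduct 12 is treated with BF3·OEt2 and Et3SiH in CH2Cl2 at −78 °C. Activation of the ketone and push from the ring oxygen can break only the bond between the alkoxy-bearing carbon and the alpha carbon. This gives a seven-membered oxocarbenium ion, which the silane reduces from the axial face. Work-up gives 14 directly, so no new compound is made (F0).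

Step 25. The hindered sulfonyl anion may add slowly to the hindered aldehyde, with competing enolisation of the aldehyde or ketone and decay of the metalated tetrazolyl sulfone. The fallback is the classical Julia–Lythgoe olefination in separate stages. Setting out from diol 21, PhSSPh/PBu3 gives the phenyl sulfide F8, (NH4)6Mo7O24·4H2O/H2O2 the phenyl sulfone F9, and Me3SiOTf/2,6-lutidine the silyl ether F10. Its lithio derivative (n-BuLi, THF, −78 °C) is added to aldehyde 30 and the alkoxide is trapped with BzCl, giving the beta-benzoyloxy sulfone F11 as a mixture of diastereomers. Sodium amalgam (Na/Hg, Na2HPO4, MeOH–THF, −20 °C) eliminates it to alkene 31 (E/Z mixture, both usable), where the route is rejoined.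

Further compounds
F1 | step 8 | (2R,3S)-1,3-bis(tert-butyldimethylsilyloxy)-2-(prop-1-en-2-yl)hept-6-yne | C#CCC[C@H](O[Si](C)(C)C(C)(C)C)[C@@H](CO[Si](C)(C)C(C)(C)C)C(C)=C
F2 | step 8 | ynone acetate of F1 | CC(=O)OC(C)(C)C(=O)C#CCC[C@H](O[Si](C)(C)C(C)(C)C)[C@@H](CO[Si](C)(C)C(C)(C)C)C(C)=C
F3 | step 8 | open-chain bis(silyl ether) furanone | CC1(C)OC(=CC1=O)CC[C@H](O[Si](C)(C)C(C)(C)C)[C@@H](CO[Si](C)(C)C(C)(C)C)C(C)=C
F4 | step 8 | tricyclic photoadduct, bis(silyl ether) | O=C1[C@@H]2C[C@@]3(C)[C@H](CO[Si](C)(C)C(C)(C)C)[C@@H](O[Si](C)(C)C(C)(C)C)CC[C@@]23OC1(C)C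
F5 | step 8 | oxepanone, bis(silyl ether) | O=C1CC[C@@]2(C)[C@H](CO[Si](C)(C)C(C)(C)C)[C@@H](O[Si](C)(C)C(C)(C)C)CC[C@@H]2OC1(C)C
F6 | step 8 | (3S)-alcohol, bis(silyl ether) | O[C@H]1CC[C@@]2(C)[C@H](CO[Si](C)(C)C(C)(C)C)[C@@H](O[Si](C)(C)C(C)(C)C)CC[C@@H]2OC1(C)C
F7 | step 8 | (3S)-benzyl ether, bis(silyl ether) | c1ccccc1CO[C@H]1CC[C@@]2(C)[C@H](CO[Si](C)(C)C(C)(C)C)[C@@H](O[Si](C)(C)C(C)(C)C)CC[C@@H]2OC1(C)C
F0 | step 9 | none | none
F8 | step 25 | phenyl sulfide of 21 | c1ccccc1CO[C@H]1CC[C@@]2(C)[C@H](CSc3ccccc3)[C@](C)(O)CC[C@@H]2OC1(C)C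
F9 | step 25 | phenyl sulfone | c1ccccc1CO[C@H]1CC[C@@]2(C)[C@H](CS(=O)(=O)c3ccccc3)[C@](C)(O)CC[C@@H]2OC1(C)C
F10 | step 25 | 7-O-trimethylsilyl phenyl sulfone | c1ccccc1CO[C@H]1CC[C@@]2(C)[C@H](CS(=O)(=O)c3ccccc3)[C@](C)(O[Si](C)(C)C)CC[C@@H]2OC1(C)C
F11 | step 25 | beta-benzoyloxy sulfone (mixture of diastereomers at the two new centres) | c1ccccc1CO[C@H]1CC[C@@]2(C)[C@H](C(S(=O)(=O)c3ccccc3)C(OC(=O)c3ccccc3)[C@H]3[C@]4(C)CCC(=O)C(C)(C)O[C@H]4CC[C@]3(C)O[Si](CC)(CC)CC)[C@](C)(O[Si](C)(C)C)CC[C@@H]2OC1(C)C
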